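**Plan**

1. Retrosynthesis: the stilbene aryl–vinyl bond is cut first (Heck), giving vinyl dihydrobenzofuran 13 and the chlorinated tetracyclic core 33. The fused dihydrofuran of the core is then cut at its C2–C3 bond, and the seven-membered ring at the bond between the 4-oxyphenyl-bearing methine (C11) and resorcinol ring A.
2. Enabling feature: in the core, the phenolic oxygen O-6 sits on benzo ring C ortho to the doubly benzylic ring carbon C5 of the dibenzocycloheptane, and the carbon to be joined to C5 is an O-bound 4-oxybenzyl CH. A 4-methoxybenzyl ether on O-6 therefore holds a benzylic C–H five atoms from C5, and C5 can be a ketone, hence a diaryl diazo compound and a donor/donor rhodium carbene.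
3. Forward ring order: dihydrobenzofuran of the vinyl fragment (step 6); a sacrificial 2,3-diaryl dihydrobenzofuran (step 13) that is opened by acid so that its C2 cation closes the seven-membered ring (step 16); the fused dihydrofuran last (step 21); then Heck union and deacetylation.
4. Stereochemistry: chiral dirhodium carboxylates set C3 of both early dihydrobenzofurans. The sacrificial one passes its C3 centre on as C10 of the core, C11 follows trans in the ring closure, and C5 is set by the ring conformation in the key insertion.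
5. Both O–CH(aryl) centres are equilibrated to trans during BBr3 demethylation, and the alkene is E from the Heck reaction; phenols travel as methyl ethers, then as acetates, so that no strong acid meets the stilbene.

Key step: step 21

Catalyst: in steps 6 and 13, the enantiomer of Rh2(PTAD)4 (PTAD = N-phthaloyl-(1-adamantyl)glycinate) that furnishes the required sense at the new C3 of the dihydrobenzofuran (3S and 3R, respectively) is the one used.
Remark: 3,5-dimethoxyphenylmagnesium chloride (THF solution) and N,3,5-trimethoxy-N-methylbenzamide are treated as catalogue items.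

**Route**

Step 1
Reactants: 1 2-bromo-4,6-dimethoxybenzaldehyde
Product: 2 2-bromo-6-hydroxy-4-methoxybenzaldehyde
Conditions: BCl3 (1.2 equiv), CH2Cl2, −78 → 0 °C; H2O
Reagents that add atoms: none
Why: Chelation of boron between the aldehyde oxygen and the ortho methoxy group directs selective ortho demethylation (Lewis-acid ether cleavage), leaving the para methoxy group intact.

Step 2
Reactants: 2 2-bromo-6-hydroxy-4-methoxybenzaldehyde; 3 4-methoxybenzyl chloride
Product: 4 2-bromo-4-methoxy-6-[(4-methoxybenzyl)oxy]benzaldehyde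
Conditions: K2CO3, KI (cat.), DMF, 60 °C
Reagents that add atoms: none
Why: Williamson ether synthesis on the only phenol installs the benzylic ether whose CH2 later becomes C2 of the dihydrobenzofuran.

Step 3
Reactants: 4 2-bromo-4-methoxy-6-[(4-methoxybenzyl)oxy]benzaldehyde; 5 3,5-dimethoxyphenylmagnesium chloride
Product: 6 (2-bromo-4-methoxy-6-[(4-methoxybenzyl)oxy]phenyl)(3,5-dimethoxyphenyl)methanol (racemic)
Conditions: THF, 0 °C → rt; aq NH4Cl
Reagents that add atoms: none
Why: Grignard 1,2-addition to the aldehyde is faster than any reaction at the aryl bromide; the carbinol centre is removed in the next step.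

Step 4
Reactants: 6 (2-bromo-4-methoxy-6-[(4-methoxybenzyl)oxy]phenyl)(3,5-dimethoxyphenyl)methanol
Product: 7 (2-bromo-4-methoxy-6-[(4-methoxybenzyl)oxy]phenyl)(3,5-dimethoxyphenyl)methanone
Conditions: Dess–Martin periodinane, CH2Cl2, rt
Reagents that add atoms: none
Why: Dess–Martin oxidation of the hindered diaryl carbinol is neutral and spares the benzylic ether and the aryl bromide.

Step 5
Reactants: 7 (2-bromo-4-methoxy-6-[(4-methoxybenzyl)oxy]phenyl)(3,5-dimethoxyphenyl)methanone
Product: 8 hydrazone of 7 (E/Z mixture)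
Conditions: N2H4·H2O (10 equiv), AcOH (cat.), n-BuOH, 110 °C
Reagents that add atoms: hydrazine, NN
Why: Acid-catalysed condensation of the small α-nucleophile with the diaryl ketone should proceed under forcing conditions despite the two ortho substituents; the unactivated aryl bromide is inert.

Step 6
Reactants: 8 hydrazone of 7
Product: 10 (2R,3S)-4-bromo-3-(3,5-dimethoxyphenyl)-6-methoxy-2-(4-methoxyphenyl)-2,3-dihydro-1-benzofuran (cis), via diazo compound 9 (not isolated)
Conditions: MnO2 (8 equiv), CH2Cl2, rt, filter; then Rh2(PTAD)4 (1 mol %, antipode chosen for 3S), CH2Cl2, 0 °C → rt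
Reagents that add atoms: none
Why: MnO2 dehydrogenates the hydrazone to the diaryl diazo compound, and the chiral dirhodium carboxylate turns it into a donor/donor carbene that inserts into one enantiotopic benzylic C–H of the ortho ether (intramolecular carbene C–H insertion); the catalyst sets C3 and the 2,3-cis isomer is the expected kinetic outcome of this reaction class.

Step 7
Reactants: 10 (2R,3S)-4-bromo-3-(3,5-dimethoxyphenyl)-6-methoxy-2-(4-methoxyphenyl)-2,3-dihydro-1-benzofuran
Product: 11 (2S,3S)-4-bromo-3-(3,5-dihydroxyphenyl)-2-(4-hydroxyphenyl)-2,3-dihydro-1-benzofuran-6-ol (trans)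
Conditions: BBr3 (8 equiv), CH2Cl2, −78 → 0 °C; H2O
Reagents that add atoms: none
Why: BBr3 cleaves the four aryl methyl ethers and, by reversible ionisation of the benzylic C2–O bond (4-oxybenzyl cation), should equilibrate C2 to the more stable 2,3-trans isomer while C3 is untouched.

Step 8
Reactants: 11 (2S,3S)-4-bromo-3-(3,5-dihydroxyphenyl)-2-(4-hydroxyphenyl)-2,3-dihydro-1-benzofuran-6-ol
Product: 12 tetraacetate of 11
Conditions: Ac2O, pyridine, DMAP (cat.), rt
Reagents that add atoms: acetic anhydride, CC(=O)OC(C)=O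
Why: Exhaustive O-acetylation gives a protecting group that tolerates palladium couplings and is removed at the end without acid.

Step 9
Reactants: 12 tetraacetate of 11
Product: 13 (2S,3S)-6-acetoxy-3-(3,5-diacetoxyphenyl)-2-(4-acetoxyphenyl)-4-ethenyl-2,3-dihydro-1-benzofuran
Conditions: Bu3Sn(CH=CH2), Pd(PPh3)4 (5 mol %), toluene, 100 °C
Reagents that add atoms: tributyl(vinyl)stannane, C=C[Sn](CCCC)(CCCC)CCCC
Why: Stille vinylation of the aryl bromide runs under neutral conditions that leave the aryl acetates and both stereocentres unchanged.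

Step 10
Reactants: 14 2-bromo-4-chlorophenol; 3 4-methoxybenzyl chloride
Product: 15 2-bromo-4-chloro-1-[(4-methoxybenzyl)oxy]benzene
Conditions: K2CO3, DMF, 50 °C
Reagents that add atoms: none
Why: Williamson ether synthesis; the chlorine is carried as a handle that survives organolithium and carbene steps until the Heck coupling.

Step 11
Reactants: 15 2-bromo-4-chloro-1-[(4-methoxybenzyl)oxy]benzene; 16 N,3,5-trimethoxy-N-methylbenzamide
Product: 18 (5-chloro-2-[(4-methoxybenzyl)oxy]phenyl)(3,5-dimethoxyphenyl)methanone, via aryllithium 17 (not isolated)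
Conditions: n-BuLi (1.05 equiv), THF, −78 °C; then 16, −78 → 0 °C; aq NH4Cl
Reagents that add atoms: none
Why: Bromine–lithium exchange is much faster than chlorine exchange at −78 °C, and the Weinreb amide stops at the ketone through its stable chelated adduct (Weinreb ketone synthesis).

Step 12
Reactants: 18 (5-chloro-2-[(4-methoxybenzyl)oxy]phenyl)(3,5-dimethoxyphenyl)methanone
Product: 19 hydrazone of 18 (E/Z mixture)
Conditions: N2H4·H2O (5 equiv), AcOH (cat.), EtOH, 80 °C
Reagents that add atoms: hydrazine, NN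
Why: Acid-catalysed condensation of hydrazine with a mono-ortho-substituted benzophenone is routine.

Step 13
Reactants: 19 hydrazone of 18
Product: 21 (2S,3R)-5-chloro-3-(3,5-dimethoxyphenyl)-2-(4-methoxyphenyl)-2,3-dihydro-1-benzofuran (cis), via diazo compound 20 (not isolated)
Conditions: MnO2 (8 equiv), CH2Cl2, rt, filter; then Rh2(PTAD)4 (1 mol %, antipode chosen for 3R), CH2Cl2, 0 °C → rt
Reagents that add atoms: none
Why: The same oxidation and donor/donor carbene C–H insertion as in step 6, with the antipodal catalyst, sets C3 (the future C10 of the core); the C2 centre is sacrificial and its configuration is irrelevant.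

Step 14
Reactants: 21 (2S,3R)-5-chloro-3-(3,5-dimethoxyphenyl)-2-(4-methoxyphenyl)-2,3-dihydro-1-benzofuran
Product: 22 (2S,3S)-3-(2-bromo-3,5-dimethoxyphenyl)-5-chloro-2-(4-methoxyphenyl)-2,3-dihydro-1-benzofuran (same spatial arrangement as 21; the C3 descriptor changes by priority only)
Conditions: NBS (1.0 equiv), CH2Cl2, −40 → 0 °C, dark
Reagents that add atoms: N-bromosuccinimide, O=C1CCC(=O)N1Br
Why: Electrophilic bromination goes to the most electron-rich ring, the 3,5-dimethoxyphenyl group, at the position para to one methoxy group and ortho to the other (the two such positions are equivalent), in preference to the crowded site between the methoxy groups.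

Step 15
Reactants: 22 (2S,3S)-3-(2-bromo-3,5-dimethoxyphenyl)-5-chloro-2-(4-methoxyphenyl)-2,3-dihydro-1-benzofuran; 16 N,3,5-trimethoxy-N-methylbenzamide
Product: 24 [2-[(2S,3R)-5-chloro-2-(4-methoxyphenyl)-2,3-dihydro-1-benzofuran-3-yl]-4,6-dimethoxyphenyl](3,5-dimethoxyphenyl)methanone, via aryllithium 23 (not isolated)
Conditions: n-BuLi (1.05 equiv), THF, −78 °C; then 16, −78 → 0 °C; aq NH4Cl
Reagents that add atoms: none
Why: Selective bromine–lithium exchange (the aryl chloride is inert) followed by Weinreb ketone synthesis attaches ring A through the carbonyl carbon that becomes C5.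

Step 16
Reactants: 24 [2-[(2S,3R)-5-chloro-2-(4-methoxyphenyl)-2,3-dihydro-1-benzofuran-3-yl]-4,6-dimethoxyphenyl](3,5-dimethoxyphenyl)methanone
Product: 25 (10R,11S)-10-(5-chloro-2-hydroxyphenyl)-1,3,6,8-tetramethoxy-11-(4-methoxyphenyl)-10,11-dihydro-5H-dibenzo[a,d][7]annulen-5-one
Conditions: TfOH (20 mol %), CH2Cl2–HFIP (4:1), 0.01 M, −30 → 0 °C; aq NaHCO3
Reagents that add atoms: none
Why: Protonation of the furan oxygen ionises the C2–O bond to a 4-methoxybenzyl cation, which is captured by the ring-A carbon ortho to the carbonyl (activated ortho and para by two methoxy groups) in an intramolecular Friedel–Crafts alkylation that closes the seven-membered ring and frees the phenol; ring A adds anti to the neighbouring aryl group so that both aryl groups become pseudo-equatorial (trans), and the former C3 centre is carried over unchanged as C10.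

Step 17
Reactants: 25 (10R,11S)-10-(5-chloro-2-hydroxyphenyl)-1,3,6,8-tetramethoxy-11-(4-methoxyphenyl)-10,11-dihydro-5H-dibenzo[a,d][7]annulen-5-one
Product: 26 (10R,11S)-10-(5-chloro-2-methoxyphenyl)-1,3,6,8-tetramethoxy-11-(4-methoxyphenyl)-10,11-dihydro-5H-dibenzo[a,d][7]annulen-5-one
Conditions: MeI, K2CO3, acetone, 50 °C
Reagents that add atoms: iodomethane, CI
Why: O-Methylation of the single phenol keeps it from competing in the later selective alkylation of O-6.

Step 18
Reactants: 26 (10R,11S)-10-(5-chloro-2-methoxyphenyl)-1,3,6,8-tetramethoxy-11-(4-methoxyphenyl)-10,11-dihydro-5H-dibenzo[a,d][7]annulen-5-one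
Product: 27 (10R,11S)-10-(5-chloro-2-methoxyphenyl)-6-hydroxy-1,3,8-trimethoxy-11-(4-methoxyphenyl)-10,11-dihydro-5H-dibenzo[a,d][7]annulen-5-one
Conditions: BCl3 (1.5 equiv), CH2Cl2, −78 → −20 °C; H2O
Reagents that add atoms: none
Why: Only the 6-methoxy group is ortho to the ketone, so boron chelation to the carbonyl directs cleavage to that ether alone.

Step 19
Reactants: 27 (10R,11S)-10-(5-chloro-2-methoxyphenyl)-6-hydroxy-1,3,8-trimethoxy-11-(4-methoxyphenyl)-10,11-dihydro-5H-dibenzo[a,d][7]annulen-5-one; 3 4-methoxybenzyl chloride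
Product: 28 (10R,11S)-10-(5-chloro-2-methoxyphenyl)-1,3,8-trimethoxy-6-[(4-methoxybenzyl)oxy]-11-(4-methoxyphenyl)-10,11-dihydro-5H-dibenzo[a,d][7]annulen-5-one
Conditions: K2CO3, KI (cat.), DMF, 60 °C
Reagents that add atoms: none
Why: Williamson ether synthesis on the only phenol places the CH2 that will become the O–CH(aryl) carbon of the last ring.

Step 20
Reactants: 28 (10R,11S)-10-(5-chloro-2-methoxyphenyl)-1,3,8-trimethoxy-6-[(4-methoxybenzyl)oxy]-11-(4-methoxyphenyl)-10,11-dihydro-5H-dibenzo[a,d][7]annulen-5-one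
Product: 29 5-hydrazinylidene derivative (hydrazone) of 28, (10R,11S)
Conditions: N2H4·H2O (10 equiv), AcOH (cat.), n-BuOH, 110 °C
Reagents that add atoms: hydrazine, NN
Why: Acid-catalysed hydrazone formation at the cyclic diaryl ketone, which carries one peri alkoxy group, is comparable to that of an ortho-alkoxy benzophenone.

Step 21
Reactants: 29 5-hydrazinylidene derivative of 28
Product: 31 cis-furan hexamethyl ether of the chlorinated tetracyclic core: 10,11-dihydro-5H-dibenzo[a,d][7]annulene with C5 and O-6 bridged by CH(4-methoxyphenyl) (2-aryl-2,3-dihydrofuran fused at C5–C5a–C6), 1,3,8-trimethoxy, 10-(5-chloro-2-methoxyphenyl), 11-(4-methoxyphenyl); 5S,10R,11S, furan C2 R (2-aryl cis to ring A), via diazo compound 30 (not isolated)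
Conditions: MnO2 (8 equiv), CH2Cl2, rt, filter; then Rh2(PTAD)4 (2 mol %, enantiomer matched to the substrate), CH2Cl2, 0 °C → rt
Reagents that add atoms: none
Why: MnO2 dehydrogenates the hydrazone to the diaryl diazo compound 30, which loses N2 on the dirhodium carboxylate to give a donor/donor rhodium carbene at C5; hydride-transfer-type insertion into a benzylic C–H of the 6-O–CH2Ar ether then forms the C5–CH(Ar) bond. The closest known reaction type is the dirhodium-catalysed intramolecular C–H insertion of ortho-benzyloxy diaryl diazomethanes to 2,3-diaryl-2,3-dihydrobenzofurans. The dihydrofuran closes in the 1,5-insertion mode (five-membered transition state), C–C bond formation being the ring-closing event on the pre-formed aryl–O–CH2 tether. C5 is controlled by the substrate: with the trans 10,11-diaryl groups pseudo-equatorial the seven-membered ring holds ring A on one face of ring C, and the metal leaves from the opposite face, where only the pseudo-axial 10-H lies, so 5-H ends syn to 10-H; the ring-flipped conformer would force the catalyst against a pseudo-axial 10-aryl group. The O–CH(Ar) centre is expected cis to ring A, the kinetic outcome of this insertion class, and is corrected in step 22. Chemoselectivity against methoxy and other benzylic C–H bonds and against azine or alkene formation is needed; it is secured because only the 6-O–CH2Ar hydrogens can reach C5 through a five-membered transition state and the carbene carbon has no α-hydrogen.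

Step 22
Reactants: 31 cis-furan hexamethyl ether of the chlorinated tetracyclic core
Product: 32 hexaphenol of the chlorinated tetracyclic core with trans furan: 1,3,8-trihydroxy, 10-(5-chloro-2-hydroxyphenyl), 11-(4-hydroxyphenyl), furan 2-(4-hydroxyphenyl); 5S,10R,11S, furan C2 S
Conditions: BBr3 (12 equiv), CH2Cl2, −78 → 0 °C; H2O
Reagents that add atoms: none
Why: BBr3 cleaves the six aryl methyl ethers and, through reversible ionisation of the benzylic C–O bond of the 2-aryl dihydrofuran, should equilibrate the O–CH(Ar) centre to the trans arrangement in which the aryl group avoids ring A; no stilbene is present yet, so acid-triggered alkene cyclisation is not possible.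

Step 23
Reactants: 32 hexaphenol of the chlorinated tetracyclic core
Product: 33 hexaacetate of 32
Conditions: Ac2O, pyridine, DMAP (cat.), rt
Reagents that add atoms: acetic anhydride, CC(=O)OC(C)=O
Why: Exhaustive O-acetylation protects the phenols for the coupling and makes the chloroarene less electron-rich for oxidative addition.

Step 24
Reactants: 33 hexaacetate of 32; 13 (2S,3S)-6-acetoxy-3-(3,5-diacetoxyphenyl)-2-(4-acetoxyphenyl)-4-ethenyl-2,3-dihydro-1-benzofuran
Product: 34 decaacetate of the target (E-stilbene)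
Conditions: Pd(P(t-Bu)3)2 (5 mol %), Cy2NMe (1.5 equiv), 1,4-dioxane, 100 °C
Reagents that add atoms: none
Why: Heck reaction of the unhindered aryl chloride (para to an acetoxy group) with the styrene, using an electron-rich bulky phosphine on zerovalent palladium, arylates the terminal alkene carbon and gives the E-alkene by syn insertion and syn β-hydride elimination; the amine base leaves the acetates intact.

Step 25
Reactants: 34 decaacetate of the target
Product: 35 CNP0266373.1 (target decaphenol; 5S,10R,11S, furan C2 S in the core; 2S,3S in the stilbene-linked dihydrobenzofuran; E-alkene)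
Conditions: NH3 (7 M in MeOH), THF, 0 °C → rt, argon
Reagents that add atoms: none
Why: Aminolysis of the ten aryl acetates is weakly basic and acid-free, so neither the stilbene nor the two 2-aryl dihydrofurans nor any stereocentre is disturbed.

**Compound list**

1 | 2-bromo-4,6-dimethoxybenzaldehyde | COc1cc(Br)c(C=O)c(OC)c1 | starting material
2 | 2-bromo-6-hydroxy-4-methoxybenzaldehyde | COc1cc(O)c(C=O)c(Br)c1 | intermediate
3 | 4-methoxybenzyl chloride | COc1ccc(CCl)cc1 | starting material
4 | 2-bromo-4-methoxy-6-[(4-methoxybenzyl)oxy]benzaldehyde | COc1cc(Br)c(C=O)c(OCc2ccc(OC)cc2)c1 | intermediate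
5 | 3,5-dimethoxyphenylmagnesium chloride | COc1cc(OC)cc([Mg]Cl)c1 | starting material
6 | (2-bromo-4-methoxy-6-[(4-methoxybenzyl)oxy]phenyl)(3,5-dimethoxyphenyl)methanol, racemic | COc1cc(Br)c(C(O)c2cc(OC)cc(OC)c2)c(OCc2ccc(OC)cc2)c1 | intermediate
7 | (2-bromo-4-methoxy-6-[(4-methoxybenzyl)oxy]phenyl)(3,5-dimethoxyphenyl)methanone | COc1cc(Br)c(C(=O)c2cc(OC)cc(OC)c2)c(OCc2ccc(OC)cc2)c1 | intermediate
8 | hydrazone of 7 | COc1cc(Br)c(C(=NN)c2cc(OC)cc(OC)c2)c(OCc2ccc(OC)cc2)c1 | intermediate
9 | diazo compound from 8 | COc1cc(Br)c(C(=[N+]=[N-])c2cc(OC)cc(OC)c2)c(OCc2ccc(OC)cc2)c1 | intermediate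
10 | (2R,3S)-4-bromo-3-(3,5-dimethoxyphenyl)-6-methoxy-2-(4-methoxyphenyl)-2,3-dihydro-1-benzofuran (cis) | Brc1cc(OC)cc2c1[C@H](c1cc(OC)cc(OC)c1)[C@H](c1ccc(OC)cc1)O2 | intermediate
11 | (2S,3S)-4-bromo-3-(3,5-dihydroxyphenyl)-2-(4-hydroxyphenyl)-2,3-dihydro-1-benzofuran-6-ol (trans) | Brc1cc(O)cc2c1[C@H](c1cc(O)cc(O)c1)[C@@H](c1ccc(O)cc1)O2 | intermediate
12 | tetraacetate of 11 | Brc1cc(OC(C)=O)cc2c1[C@H](c1cc(OC(C)=O)cc(OC(C)=O)c1)[C@@H](c1ccc(OC(C)=O)cc1)O2 | intermediate
13 | (2S,3S)-6-acetoxy-3-(3,5-diacetoxyphenyl)-2-(4-acetoxyphenyl)-4-ethenyl-2,3-dihydro-1-benzofuran | C=Cc1cc(OC(C)=O)cc2c1[C@H](c1cc(OC(C)=O)cc(OC(C)=O)c1)[C@@H](c1ccc(OC(C)=O)cc1)O2 | intermediate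
14 | 2-bromo-4-chlorophenol | Oc1ccc(Cl)cc1Br | starting material
15 | 2-bromo-4-chloro-1-[(4-methoxybenzyl)oxy]benzene | COc1ccc(COc2ccc(Cl)cc2Br)cc1 | intermediate
16 | N,3,5-trimethoxy-N-methylbenzamide | CON(C)C(=O)c1cc(OC)cc(OC)c1 | starting material
17 | aryllithium from 15 | COc1ccc(COc2ccc(Cl)cc2[Li])cc1 | intermediate
18 | (5-chloro-2-[(4-methoxybenzyl)oxy]phenyl)(3,5-dimethoxyphenyl)methanone | COc1ccc(COc2ccc(Cl)cc2C(=O)c2cc(OC)cc(OC)c2)cc1 | intermediate
19 | hydrazone of 18 | COc1ccc(COc2ccc(Cl)cc2C(=NN)c2cc(OC)cc(OC)c2)cc1 | intermediate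
20 | diazo compound from 19 | COc1ccc(COc2ccc(Cl)cc2C(=[N+]=[N-])c2cc(OC)cc(OC)c2)cc1 | intermediate
21 | (2S,3R)-5-chloro-3-(3,5-dimethoxyphenyl)-2-(4-methoxyphenyl)-2,3-dihydro-1-benzofuran (cis) | Clc1ccc2c(c1)[C@@H](c1cc(OC)cc(OC)c1)[C@@H](c1ccc(OC)cc1)O2 | intermediate
22 | (2S,3S)-3-(2-bromo-3,5-dimethoxyphenyl)-5-chloro-2-(4-methoxyphenyl)-2,3-dihydro-1-benzofuran (cis) | Clc1ccc2c(c1)[C@@H](c1cc(OC)cc(OC)c1Br)[C@@H](c1ccc(OC)cc1)O2 | intermediate
23 | aryllithium from 22 | Clc1ccc2c(c1)[C@@H](c1cc(OC)cc(OC)c1[Li])[C@@H](c1ccc(OC)cc1)O2 | intermediate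
24 | [2-[(2S,3R)-5-chloro-2-(4-methoxyphenyl)-2,3-dihydro-1-benzofuran-3-yl]-4,6-dimethoxyphenyl](3,5-dimethoxyphenyl)methanone | Clc1ccc2c(c1)[C@@H](c1cc(OC)cc(OC)c1C(=O)c1cc(OC)cc(OC)c1)[C@@H](c1ccc(OC)cc1)O2 | intermediate
25 | (10R,11S)-10-(5-chloro-2-hydroxyphenyl)-1,3,6,8-tetramethoxy-11-(4-methoxyphenyl)-10,11-dihydro-5H-dibenzo[a,d][7]annulen-5-one | COc1ccc([C@H]2c3c(OC)cc(OC)cc3C(=O)c3c(OC)cc(OC)cc3[C@@H]2c2cc(Cl)ccc2O)cc1 | intermediate
26 | (10R,11S)-10-(5-chloro-2-methoxyphenyl)-1,3,6,8-tetramethoxy-11-(4-methoxyphenyl)-10,11-dihydro-5H-dibenzo[a,d][7]annulen-5-one | COc1ccc([C@H]2c3c(OC)cc(OC)cc3C(=O)c3c(OC)cc(OC)cc3[C@@H]2c2cc(Cl)ccc2OC)cc1 | intermediate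
27 | (10R,11S)-10-(5-chloro-2-methoxyphenyl)-6-hydroxy-1,3,8-trimethoxy-11-(4-methoxyphenyl)-10,11-dihydro-5H-dibenzo[a,d][7]annulen-5-one | COc1ccc([C@H]2c3c(OC)cc(OC)cc3C(=O)c3c(O)cc(OC)cc3[C@@H]2c2cc(Cl)ccc2OC)cc1 | intermediate
28 | (10R,11S)-10-(5-chloro-2-methoxyphenyl)-1,3,8-trimethoxy-6-[(4-methoxybenzyl)oxy]-11-(4-methoxyphenyl)-10,11-dihydro-5H-dibenzo[a,d][7]annulen-5-one | COc1ccc([C@H]2c3c(OC)cc(OC)cc3C(=O)c3c(OCc4ccc(OC)cc4)cc(OC)cc3[C@@H]2c2cc(Cl)ccc2OC)cc1 | intermediate
29 | 5-hydrazinylidene derivative (hydrazone) of 28 | COc1ccc([C@H]2c3c(OC)cc(OC)cc3C(=NN)c3c(OCc4ccc(OC)cc4)cc(OC)cc3[C@@H]2c2cc(Cl)ccc2OC)cc1 | intermediate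
30 | 5-diazo compound from 29 | COc1ccc([C@H]2c3c(OC)cc(OC)cc3C(=[N+]=[N-])c3c(OCc4ccc(OC)cc4)cc(OC)cc3[C@@H]2c2cc(Cl)ccc2OC)cc1 | intermediate
31 | cis-furan hexamethyl ether of the chlorinated tetracyclic core (5S,10R,11S, furan C2 R) | COc1ccc([C@H]2c3c(OC)cc(OC)cc3[C@H]3c4c(cc(OC)cc4[C@@H]2c2cc(Cl)ccc2OC)O[C@H]3c2ccc(OC)cc2)cc1 | intermediate
32 | hexaphenol of the chlorinated tetracyclic core, trans furan (5S,10R,11S, furan C2 S) | Oc1ccc([C@H]2c3c(O)cc(O)cc3[C@H]3c4c(cc(O)cc4[C@@H]2c2cc(Cl)ccc2O)O[C@@H]3c2ccc(O)cc2)cc1 | intermediate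
33 | hexaacetate of 32 | CC(=O)Oc1ccc([C@H]2c3c(OC(C)=O)cc(OC(C)=O)cc3[C@H]3c4c(cc(OC(C)=O)cc4[C@@H]2c2cc(Cl)ccc2OC(C)=O)O[C@@H]3c2ccc(OC(C)=O)cc2)cc1 | intermediate
34 | decaacetate of the target | CC(=O)Oc1ccc([C@H]2c3c(OC(C)=O)cc(OC(C)=O)cc3[C@H]3c4c(cc(OC(C)=O)cc4[C@@H]2c2cc(/C=C/c4cc(OC(C)=O)cc5c4[C@H](c4cc(OC(C)=O)cc(OC(C)=O)c4)[C@@H](c4ccc(OC(C)=O)cc4)O5)ccc2OC(C)=O)O[C@@H]3c2ccc(OC(C)=O)cc2)cc1 | intermediate
35 | CNP0266373.1 | Oc1ccc([C@H]2c3c(O)cc(O)cc3[C@H]3c4c(cc(O)cc4[C@@H]2c2cc(/C=C/c4cc(O)cc5c4[C@H](c4cc(O)cc(O)c4)[C@@H](c4ccc(O)cc4)O5)ccc2O)O[C@@H]3c2ccc(O)cc2)cc1 | target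

**Step count and risks**

Total step count: 25. Longest linear sequence: 16 steps (steps 10–25, from 14 to 35); the vinyl fragment 13 takes 9 steps (steps 1–9).

Steps most likely to fail:

1. Step 16. Capture of the benzylic cation by the carbonyl oxygen, or loss of the adjacent methine proton (which would erode the configuration carried from C3), may outrun C–C bond formation at ring A, which is deactivated by the ortho carbonyl group. Fallback: set out from bromide 22 and cyclise at the alcohol oxidation level, where ring A is a benzyl-type, non-deactivated nucleophile. Bromine–lithium exchange as in step 15 and addition to 3,5-dimethoxybenzaldehyde should give the benzhydrol F1. Catalytic TfOH in CH2Cl2–HFIP at high dilution should then open the dihydrofuran and close the seven-membered ring to the trans-10,11-diaryl dibenzosuberol F2; the benzhydryl position ionises reversibly and returns to the alcohol on aqueous work-up. Oxidation of the doubly benzylic alcohol with MnO2 leads back to the route at 25.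

2. Step 21 (with its enabling condensation, step 20). The hydrazone may not form at the hindered carbonyl, the diazo compound may divert to azine or carbene dimer, or face selection at the carbene carbon may be insufficient. Fallback: set out from hydroxy ketone 27 and close the same ring by C–O bond formation under thermodynamic control. Addition of 4-methoxybenzylmagnesium chloride (excess, THF) should give the tertiary alcohol F3. Acid (TFA, CH2Cl2) should dehydrate it to the benzylidene, protonate at C5 and let the peri phenol trap the resulting 4-methoxybenzyl cation, giving the trans-furan hexamethyl ether F4 with the aryl groups at C10 and C11 pseudo-equatorial. Demethylation of F4 under the conditions of step 22 leads back to the route at 32.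

3. Step 24. Slow oxidative addition to the chloroarene, or slow insertion of the ortho-substituted styrene, may lead to catalyst decomposition, acetate loss or alkene migration at the most advanced stage. Fallback: set out from chloride 33 and form the stilbene by olefin metathesis instead. Stille vinylation (tributyl(vinyl)stannane, Pd(P(t-Bu)3)2, CsF, dioxane) should give the styrene hexaacetate F5. Cross-metathesis of F5 with 13 (second-generation Hoveyda–Grubbs catalyst, CH2Cl2, 40 °C), in which the ortho-substituted styrene 13 homodimerises slowly, should give the E-stilbene and lead back to the route at 34.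

**Further compounds**

F1 | step 16 | [2-[(2S,3R)-5-chloro-2-(4-methoxyphenyl)-2,3-dihydro-1-benzofuran-3-yl]-4,6-dimethoxyphenyl](3,5-dimethoxyphenyl)methanol (carbinol epimers) | Clc1ccc2c(c1)[C@@H](c1cc(OC)cc(OC)c1C(O)c1cc(OC)cc(OC)c1)[C@@H](c1ccc(OC)cc1)O2
F2 | step 16 | (10R,11S)-10-(5-chloro-2-hydroxyphenyl)-1,3,6,8-tetramethoxy-11-(4-methoxyphenyl)-10,11-dihydro-5H-dibenzo[a,d][7]annulen-5-ol (C5 epimers) | COc1ccc([C@H]2c3c(OC)cc(OC)cc3C(O)c3c(OC)cc(OC)cc3[C@@H]2c2cc(Cl)ccc2O)cc1
F3 | step 21 | (10R,11S)-10-(5-chloro-2-methoxyphenyl)-1,3,8-trimethoxy-5-(4-methoxybenzyl)-11-(4-methoxyphenyl)-10,11-dihydro-5H-dibenzo[a,d][7]annulene-5,6-diol (C5 epimers) | COc1ccc([C@H]2c3c(OC)cc(OC)cc3C(O)(Cc3ccc(OC)cc3)c3c(O)cc(OC)cc3[C@@H]2c2cc(Cl)ccc2OC)cc1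
F4 | step 21 | trans-furan hexamethyl ether of the chlorinated tetracyclic core (5S,10R,11S, furan C2 S) | COc1ccc([C@H]2c3c(OC)cc(OC)cc3[C@H]3c4c(cc(OC)cc4[C@@H]2c2cc(Cl)ccc2OC)O[C@@H]3c2ccc(OC)cc2)cc1
F5 | step 24 | hexaacetate of the tetracyclic core bearing ethenyl in place of chlorine | CC(=O)Oc1ccc([C@H]2c3c(OC(C)=O)cc(OC(C)=O)cc3[C@H]3c4c(cc(OC(C)=O)cc4[C@@H]2c2cc(C=C)ccc2OC(C)=O)O[C@@H]3c2ccc(OC(C)=O)cc2)cc1
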